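A closed, stirred two-phase vessel holds the starting material and the protic impurity in the first phase, while the reagent is charged to the second and must cross into the reaction phase before it can react.

starting material 10 mM; reagent in the second phase 4.00 equiv; protic impurity 2.00 mM; time 50 s; volume of the second phase over the first 2.0

    starting material ⇌ dormant form (K1 = 2.4, k1 = 0.020 s⁻¹)
    starting material + protic impurity → quenched substrate (k2 = 16 M⁻¹ s⁻¹)
    starting material + reagent in the reaction phase → product (k3 = 23 M⁻¹ s⁻¹)
    reagent in the reaction phase ⇌ reagent in the second phase, rate k4*([reagent in the reaction phase] - [reagent in the second phase]/K4) per volume of the first phase (K4 = 0.77, k4 = 0.21 s⁻¹)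

- in the second phase: reagent in the second phase; everything else is in the first
- charges count per volume of the first phase; a concentration in a rate is the amount of a species over the volume of its own phase; every rate counts per litre of the first phase
- run time (flask): 50 s

* how much product there is at 50 s, in percent of the starting material charged
* the change that raises the amount of product at 50 s, in percent of the starting material charged most ("none" if none brings more than 2 percentage points) (Thursday's / Saturday's / none)
* amount of product at 50 s, in percent of the starting material charged, after Thursday's

Two numbers seem not to fit. The charge amounts to 40.0 mM of reagent per volume of the first phase, yet with the partition settled and nothing consumed, c(reagent in the reaction phase) is 15.7 mM, less than the charge. The reason is the balance: the second phase has 2.0 volumes and holds 0.77 times the reaction-phase concentration.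

free share = 1 / (1 + 2.0 × 0.77) = 39.4%

This free share, the part of the unconsumed reagent standing in the reaction phase once the partition has settled, is what this reckoning carries. The partition relaxes with a half-life of 2.00 s, shorter than the 22 s and 35 s of the two leaks.

With one charge of starting material consumed, the reaction phase holds:

c(reagent in the reaction phase) = (40.0 mM − 10 mM) × 39.4% = 11.8 mM

Starting material then runs down pseudo-first-order routes, with the impurity held at its charge: to product 0.272 s⁻¹, to quenched substrate 0.0320 s⁻¹, to dormant form 0.020 s⁻¹, forward step alone. The route to product has a half-life of 2.55 s, longer than the partition's 2.00 s by a factor of 1.27, so taking the partition as settled is a rough step, and the lag before it goes uncounted in this sum.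

product share = 0.272 s⁻¹ / (0.272 s⁻¹ + 0.0320 s⁻¹ + 0.020 s⁻¹) = 83.9%

The transfer coefficient does not enter, so after Thursday's this reckoning stays at 83.9%. Saturday's raises the share to 92.4%, which makes the choice Saturday's.

The forecast says 82% (78% to 86%), and 86.5% after Thursday's (83% to 90%). It picks Saturday's, since doubling the reagent “doubles the plateau concentration”. Its y lies below the reckoning here, and its Thursday value above it.

The simulation gives 82.4%, 85.0% after Thursday's, and Saturday's as the best change, worth 5.6 percentage points against 2.6 points for Thursday's.

The neighbour flask starts from 4.0 mM of starting material with the same 4.00 equiv of reagent, and its protic impurity comes to 0.500 equiv. The free share stays 39.4%, so the neighbour's reaction phase should hold 4.72 mM of reagent, and the same sum gives a product share of 67.6%. In the neighbour flask at 50.0 s, the reaction phase holds 5.21 mM of reagent, with 68.9% product, 19.6% quenched substrate and 10.9% dormant form.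

(The constants come from no measurement; the rest is arithmetic.)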